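The earlier runs and the new flask were generated by integration on assumed constants.

Late in the amber run, target gained just 1.7 percentage points between 5.00 h and 6.00 h, so I asked what was slowing it. I supposed that each electrophile reacted cost two nucleophile and that the rate followed the product of both free concentrations. On that supposition the logarithm of the ratio of free nucleophile to free electrophile moves in a straight line with time. I called its slope per hour the ratio drift: the rate constant times the gap between two electrophile charges and the nucleophile charge. The drift changes sign at a nucleophile charge of 0.260 M; Sunday's 0.195 M stands below that crossing, with nucleophile the limiting reagent.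

| flask | electrophile | nucleophile | remark | time |
|---|---|---|---|---|
| green | 0.13 M | 0.195 M | run made earlier |  |
| grey | 0.087 M | 0.195 M | run made earlier |  |
| amber | 0.20 M | 0.195 M | run made earlier |  |
| ochre | 0.13 M | 0.29 M | run made earlier |  |
| Sunday's | 0.13 M | 0.195 M | everything together at the start | 8.0 h |
| Friday's | 0.13 M | 0.195 M (fed, over 80 min) | all else is in the flask from the start; the feed brings no volume worth counting | 8.0 h |
| Saturday's | 0.13 M (fed, over 5.0 h) | 0.195 M | all else is in the flask from the start; the feed brings no volume worth counting | 8.0 h |
| Monday's | 0.13 M | 0.195 M (fed, over 5.0 h) | all else is in the flask from the start; the feed brings no volume worth counting | 8.0 h |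

- green (time / h: target / %, electrophile / %): 1.33: 10.5, 88.2; 2.50: 20.0, 79.6; 4.00: 27.2, 71.5; 5.00: 30.3, 68.5
- grey (time / h: target / %, electrophile / %): 0.833: 7.9, 91.7; 2.50: 20.9, 79.9; 4.00: 28.6, 70.8; 6.00: 38.3, 60.8
- amber (time / h: target / %, electrophile / %): 1.50: 12.6, 86.7; 3.00: 20.6, 79.9; 5.00: 27.8, 70.1; 6.00: 29.5, 67.8
- ochre (time / h: target / %, electrophile / %): 0.833: 11.4, 88.9; 2.50: 27.3, 72.0; 4.00: 38.2, 61.1; 6.00: 46.5, 50.9

(each reading ± 0.5 percentage points)



- which flask leads in amount of target, in percent of the electrophile charged ("all alike" within 1.5 percentage points) (Sunday's / Friday's / Saturday's / Monday's / all alike)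
- how much target is there at the end, in percent of the electrophile charged: Sunday's
- how much target is there at the end, in percent of the electrophile charged: Friday's
- how much target is there at the end, in percent of the electrophile charged: Saturday's
- how much target is there at the end, in percent of the electrophile charged: Monday's

I reckoned Sunday's in two ways. The green run's target at 5.00 h, read as electrophile reacted, gave a drift of 0.0313 h⁻¹. With a gap of 0.0650 M and a starting ratio of 1.50, that gave 39.9 % target at 8.0 h. The amber run has a wider gap, 0.205 M. Its last target reading, scaled down by the gaps, gave a drift of 0.0306 h⁻¹ and 39.5 % target. A reading scatters by 0.5 points. The two figures came from different flasks, both short of nucleophile but with gaps a factor of 3.15 apart, and they differed by 0.40 points, so I trusted them.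

For the fed flasks I counted a steady feed as a late start by half its length. Keeping the green drift, that gave 38.1 % for Friday's and 32.2 % for Saturday's and Monday's alike. Sunday's led Friday's by 1.8 points, barely more than the margin.

The forecast gave 39.5 %, 37.8 %, 32 % and 31.8 % for Sunday's, Friday's, Saturday's and Monday's, and chose Sunday's: “Feeding only loses reaction time, so Sunday leads, narrowly over Friday.” The flasks gave 39.8 %, 38.2 %, 32.5 % and 32.3 % in that order, with Sunday's ahead.

    target → over-reaction product (k = 2.79 × 10⁻⁶ s⁻¹)
    nucleophile + acid set free ⇌ protonated nucleophile, settled at all times (K = 721 L mol⁻¹)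
    electrophile + acid set free ⇌ idle adduct, settled at all times (K = 11.2 L mol⁻¹)
    crystals ⇌ acid set free, rate k4*(cs4 - [acid set free]) while solid is left; crystals form when [acid set free] > cs4 (solubility = 0.100 M, k = 0.00115 s⁻¹)
    electrophile + nucleophile → acid set free + target (k = 1.46 × 10⁻⁴ L mol⁻¹ s⁻¹)

In Sunday's, target's half-life toward over-reaction product, 69 h, was longer than the electrophile's half-life toward target, 6.8 h, and at 8.00 h the flask held 39.8 % target against 1.99 % over-reaction product. Its ratio of free nucleophile to free electrophile then stood at 1.17, where the drift had reckoned 1.17.

The neighbour of Monday's charged with 0.49 M nucleophile lies above the crossing, so its ratio climbs, at 0.111 h⁻¹, with electrophile now limiting, and the drift gives 64.1 % target. The computed flask held 63.6 % at 8.00 h.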